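The pyran ring is cut at C2–C3 and at O1–C8a, which makes O1, C2 and both methyl groups a molecule of acetone. A ketone at C4, absent from the target and removed in step 3, turns C3 into an enolate carbon and activates C8a of the benzene ring, ortho to it, for fluoride displacement. The precursor is 2,6-difluoro-4-methoxyacetophenone: its enolate adds to acetone and the tertiary alkoxide closes the ring by SNAr in the same flask. The two fluorines are equivalent, so either closure gives one chromanone; the fluorine left at C5 then steers lithiation to C6 and is finally exchanged for the C5 hydroxyl.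

Key step: step 2

Remark: atom numbers are those of the 2H-chromene skeleton (O1, C2, C3, C4, C4a, C5 to C8, C8a); the target is written as its diketo tautomer and is expected to exist largely as the hydrogen-bonded enol of the same constitution.

Step 1
Reactants: 1 3,5-difluoroanisole; 2 N-methoxy-N-methylacetamide
Product: 4 1-(2,6-difluoro-4-methoxyphenyl)ethan-1-one, via aryllithium 3 (not isolated)
Conditions: n-BuLi (1.05 equiv), THF, −78 °C; then 2, −78 °C to 0 °C; aq. HCl
Reagents that add atoms: none
Why: Directed ortho-lithiation should take place at the most acidic C–H, the one flanked by both fluorines, and the Weinreb ketone synthesis stops at the methyl ketone; no stereocenter is formed.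

Step 2
Reactants: 4 1-(2,6-difluoro-4-methoxyphenyl)ethan-1-one; 5 acetone
Product: 8 5-fluoro-7-methoxy-2,2-dimethylchroman-4-one, via lithium enolate 6 (not isolated), via lithium aldolate 7 (not isolated)
Conditions: LiN(SiMe3)2 (1.1 equiv), THF, −78 °C; 5 (3 equiv), −78 °C; then DMPU, −78 °C to 40 °C
Reagents that add atoms: none
Why: LiN(SiMe3)2 deprotonates the acetyl group of 4 to the lithium enolate 6, whose carbon (future C3) adds to the carbonyl carbon of acetone (future C2) to give the tertiary lithium aldolate 7. The alkoxide oxygen of 7 (future O1) then attacks the fluorine-bearing ring carbon ortho to the ketone (future C8a), and fluoride leaves from a Meisenheimer intermediate whose charge is taken up by the C4 carbonyl, so that the C–C bond and the aryl ether bond form in one flask. The closest known reaction types are the Kabbe chromanone synthesis (aldol of an acetophenone with acetone, then ring closure through oxygen) and the intramolecular SNAr etherification of 2-fluoroaryl ketones, joined here as an aldol–SNAr domino. The pyranone ring closes by a 6-exo-trig addition–elimination at the sp2 carbon C8a, and no stereocenter is formed. The step needs ring closure to outrun retro-aldol cleavage and E1cB dehydration of 7: retro-aldol only returns 6 and acetone, which recombine, whereas loss of fluoride is irreversible, and the low-temperature addition with a non-nucleophilic lithium base followed by DMPU to free the alkoxide should keep dehydration slow. Site selectivity is not an issue, because the two ortho fluorines of 4 are related by symmetry.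

Step 3
Reactants: 8 5-fluoro-7-methoxy-2,2-dimethylchroman-4-one
Product: 10 5-fluoro-7-methoxy-2,2-dimethyl-2H-chromene, via chromanol 9 (not isolated)
Conditions: NaBH4, MeOH–THF, 0 °C to rt; extraction into toluene, then p-TsOH·H2O (cat.), toluene, 80 °C
Reagents that add atoms: none
Why: Hydride reduction of the aryl ketone should give the racemic benzylic alcohol 9, which loses water by acid-catalysed E1 dehydration through a cation stabilised by O1 and the C7 methoxy group; C2 carries no hydrogen, so only the C3=C4 alkene can form and the stereocenter of 9 disappears.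

Step 4
Reactants: 10 5-fluoro-7-methoxy-2,2-dimethyl-2H-chromene; 2 N-methoxy-N-methylacetamide
Product: 12 1-(5-fluoro-7-methoxy-2,2-dimethyl-2H-chromen-6-yl)ethan-1-one, via aryllithium 11 (not isolated)
Conditions: n-BuLi (1.05 equiv), THF, −78 °C; then 2, −78 °C to −20 °C; aq. NH4Cl
Reagents that add atoms: none
Why: Directed ortho-lithiation at −78 °C should select C6–H, flanked by fluorine and methoxy, over C8–H between two alkoxy groups, which is lithiated only at higher temperature, and the Weinreb ketone synthesis then installs the acetyl group.

Step 5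
Reactants: 12 1-(5-fluoro-7-methoxy-2,2-dimethyl-2H-chromen-6-yl)ethan-1-one
Product: 14 1-(5-hydroxy-7-methoxy-2,2-dimethyl-2H-chromen-6-yl)ethan-1-one, via sulfonylethyl ether 13 (not isolated)
Conditions: MeSO2CH2CH2OH (2.5 equiv), NaH (2.2 equiv), DMF, 0 °C; then 12, 0 °C to 40 °C; aq. HCl
Reagents that add atoms: 2-(methylsulfonyl)ethanol CS(=O)(=O)CCO
Why: SNAr of the C5 fluoride, now ortho to the C6 acetyl group, by the alkoxide should give ether 13, from which E1cB loss of methyl vinyl sulfone unmasks the phenoxide, so the reagent acts as a hydroxide surrogate without strong aqueous base.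

Step 6
Reactants: 14 1-(5-hydroxy-7-methoxy-2,2-dimethyl-2H-chromen-6-yl)ethan-1-one; 15 benzoyl chloride
Product: 16 1-(5-hydroxy-7-methoxy-2,2-dimethyl-2H-chromen-6-yl)-3-phenylpropane-1,3-dione (target)
Conditions: LiN(SiMe3)2 (3.3 equiv), THF, −78 °C to −10 °C; then 15 (1.05 equiv), −78 °C to rt; aq. HCl
Reagents that add atoms: none
Why: Claisen-type C-acylation, the one-flask counterpart of the Baker–Venkataraman sequence: the phenoxide–enolate dianion should attack benzoyl chloride through its carbon terminus, and the more acidic diketone formed is deprotonated by the third equivalent of base, which protects it from a second acylation.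

Compound list
1 | 3,5-difluoroanisole | COc1cc(F)cc(F)c1 | starting material
2 | N-methoxy-N-methylacetamide | CC(=O)N(C)OC | starting material
3 | (2,6-difluoro-4-methoxyphenyl)lithium | COc1cc(F)c([Li])c(F)c1 | intermediate
4 | 1-(2,6-difluoro-4-methoxyphenyl)ethan-1-one | COc1cc(F)c(C(C)=O)c(F)c1 | intermediate
5 | acetone | CC(C)=O | starting material
6 | lithium 1-(2,6-difluoro-4-methoxyphenyl)ethen-1-olate | COc1cc(F)c(C(=C)O[Li])c(F)c1 | intermediate
7 | lithium 4-(2,6-difluoro-4-methoxyphenyl)-2-methyl-4-oxobutan-2-olate | COc1cc(F)c(C(=O)CC(C)(C)O[Li])c(F)c1 | intermediate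
8 | 5-fluoro-7-methoxy-2,2-dimethylchroman-4-one | COc1cc(F)c2C(=O)CC(C)(C)Oc2c1 | intermediate
9 | 5-fluoro-7-methoxy-2,2-dimethylchroman-4-ol (racemic) | COc1cc(F)c2C(O)CC(C)(C)Oc2c1 | intermediate
10 | 5-fluoro-7-methoxy-2,2-dimethyl-2H-chromene | COc1cc(F)c2C=CC(C)(C)Oc2c1 | intermediate
11 | (5-fluoro-7-methoxy-2,2-dimethyl-2H-chromen-6-yl)lithium | COc1cc2OC(C)(C)C=Cc2c(F)c1[Li] | intermediate
12 | 1-(5-fluoro-7-methoxy-2,2-dimethyl-2H-chromen-6-yl)ethan-1-one | COc1cc2OC(C)(C)C=Cc2c(F)c1C(C)=O | intermediate
13 | 1-{7-methoxy-2,2-dimethyl-5-[2-(methylsulfonyl)ethoxy]-2H-chromen-6-yl}ethan-1-one | COc1cc2OC(C)(C)C=Cc2c(OCCS(C)(=O)=O)c1C(C)=O | intermediate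
14 | 1-(5-hydroxy-7-methoxy-2,2-dimethyl-2H-chromen-6-yl)ethan-1-one | COc1cc2OC(C)(C)C=Cc2c(O)c1C(C)=O | intermediate
15 | benzoyl chloride | O=C(Cl)c1ccccc1 | starting material
16 | 1-(5-hydroxy-7-methoxy-2,2-dimethyl-2H-chromen-6-yl)-3-phenylpropane-1,3-dione | COc1cc2c(c(O)c1C(=O)CC(=O)c1ccccc1)C=CC(C)(C)O2 | target

Total step count: 6
Longest linear sequence: 6 steps (1 to 16)

Steps most likely to fail

Step 2 (key step). The aldolate 7 may revert to 6 and acetone, or lose water to the unsaturated ketone, faster than it closes onto the ring, so that 4 is recovered or the enone builds up. The fallback keeps the same two ring bonds but forms them at the alkene oxidation level; it sets out from 1 and comes back to the route at 10, so that steps 2 and 3 are both replaced. Lithiation of 1 (n-BuLi, THF, −78 °C) and a DMF quench should give 2,6-difluoro-4-methoxybenzaldehyde F1. Stork–Zhao olefination (iodomethyltriphenylphosphonium iodide, NaN(SiMe3)2, THF–DMPU, −78 °C) should give (Z)-1,3-difluoro-2-(2-iodovinyl)-5-methoxybenzene F2. Iodine–lithium exchange with retention of alkene geometry (t-BuLi, 2 equiv, Et2O, −78 °C) and addition to acetone 5 should give lithium (Z)-4-(2,6-difluoro-4-methoxyphenyl)-2-methylbut-3-en-2-olate F3. On addition of DMPU and warming to about 60 °C, F3 should close by intramolecular SNAr to chromene 10; the ring is then activated only inductively by the meta fluorine and methoxy group, hence the higher temperature.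

Step 5. Fluoride displacement may be sluggish because the C6 acetyl group, flanked by fluorine and methoxy, is twisted out of conjugation and is partly enolised by the alkoxide. The fallback lets the side chain itself displace the fluoride; it sets out from 12 and comes back to the route at 16, replacing steps 5 and 6. C-benzoylation of 12 (LiN(SiMe3)2, 2.2 equiv, THF, −78 °C; then 15) should give 1-(5-fluoro-7-methoxy-2,2-dimethyl-2H-chromen-6-yl)-3-phenylpropane-1,3-dione F4. Treatment with K2CO3 in DMF at 80 °C should close the enolate oxygen onto C5 by intramolecular SNAr to the pyranoflavone 5-methoxy-8,8-dimethyl-2-phenyl-4H,8H-pyrano[2,3-f]chromen-4-one F5. Brief treatment with KOH in aqueous pyridine at about 50 °C, followed by acidification, should open the pyranone ring by hydroxide addition and retro-oxa-Michael cleavage to 16; this alkaline opening of flavones to 2-hydroxydibenzoylmethanes must be stopped before retro-Claisen scission sets in.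

Step 4. The hindered aryllithium 11 may take a proton from the enolisable amide 2 instead of adding to it, which returns 10, or may lose LiF to an aryne on warming. The fallback replaces the acyl substitution by carbonyl addition and oxidation; it sets out from 10 (through 11) and comes back to the route at 12. Trapping 11 at −78 °C with acetaldehyde, which adds much faster than it is deprotonated, should give 1-(5-fluoro-7-methoxy-2,2-dimethyl-2H-chromen-6-yl)ethan-1-ol F6 as the racemate. Oxidation with Dess–Martin periodinane (CH2Cl2, NaHCO3, rt) should then give 12.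

Further compounds
F1 | step 2 | 2,6-difluoro-4-methoxybenzaldehyde | COc1cc(F)c(C=O)c(F)c1
F2 | step 2 | (Z)-1,3-difluoro-2-(2-iodovinyl)-5-methoxybenzene | COc1cc(F)c(/C=C\I)c(F)c1
F3 | step 2 | lithium (Z)-4-(2,6-difluoro-4-methoxyphenyl)-2-methylbut-3-en-2-olate | COc1cc(F)c(/C=C\C(C)(C)O[Li])c(F)c1
F4 | step 5 | 1-(5-fluoro-7-methoxy-2,2-dimethyl-2H-chromen-6-yl)-3-phenylpropane-1,3-dione | COc1cc2OC(C)(C)C=Cc2c(F)c1C(=O)CC(=O)c1ccccc1
F5 | step 5 | 5-methoxy-8,8-dimethyl-2-phenyl-4H,8H-pyrano[2,3-f]chromen-4-one | COc1cc2OC(C)(C)C=Cc2c2oc(-c3ccccc3)cc(=O)c12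
F6 | step 4 | 1-(5-fluoro-7-methoxy-2,2-dimethyl-2H-chromen-6-yl)ethan-1-ol (racemic) | COc1cc2OC(C)(C)C=Cc2c(F)c1C(C)O
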